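The cyclononadiene ring is numbered C1 (bearing CHO) to C9 (bearing CH2OAc). The route rests on the C2–C3 bond of the skipped diene C1=C2–C3–C4=C5: C2, the β-carbon of the enal, is treated as the methyl carbon of a C1 methyl ketone, and C3 as the terminus of an (E)-allylic acetate. A palladium-catalysed allylic alkylation of the kinetic ketone enolate closes the nine-membered ring with the 4E olefin in place; the formyl carbon is added later by carbonylation of the C1 enol triflate. The open-chain precursor comes from (S)-citronellal through an organocatalytic nitro-Michael addition (C8, C9) and a vinylogous aldol (C7, C4=C5).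

Key step: step 10

Assumption: the (S,S)-bisphosphoramide of step 4 is taken to deliver the dienolate to the Si face of the aldehyde; should a model aldehyde show the opposite sense, its (R,R)-enantiomer is used.

Step 1
Reactants: 1 (tert-butyldimethylsilyloxy)acetaldehyde; 2 nitromethane
Product: 5 (E)-tert-butyldimethyl[(3-nitroprop-2-en-1-yl)oxy]silane, via nitro alcohol 3 (not isolated), via nitro mesylate 4 (not isolated)
Conditions: 2 (5 equiv), KOtBu (5 mol %), THF/tBuOH, 0 °C; then MsCl, Et3N, CH2Cl2, −40 °C → 0 °C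
Reagents that add atoms: none
Why: Henry addition followed by mesylation and E1cB elimination should give the conjugated nitroalkene as the more stable E isomer.

Step 2
Reactants: 5 silyloxy nitroalkene; 6 (S)-citronellal
Product: 7 (2R,3S)-2-[(2R)-1-[(tert-butyldimethylsilyl)oxy]-3-nitropropan-2-yl]-3,7-dimethyloct-6-enal
Conditions: 6 (1.5 equiv), (S)-α,α-diphenylprolinol trimethylsilyl ether (10 mol %), 4-nitrophenol (20 mol %), toluene, 0 °C → rt
Reagents that add atoms: none
Why: In this enamine-catalysed Michael addition the E-enamine of 6, shielded on one face by the diarylsilyloxymethyl group, should add to the nitroalkene through the acyclic synclinal transition state, setting C2 (R) and the branch carbon (R) syn under catalyst control while C3 (S) comes from 6.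

Step 3
Reactants: 8 methyl 3-methylbut-2-enoate
Product: 9 (Z)-tert-butyl[(1-methoxy-3-methylbuta-1,3-dien-1-yl)oxy]dimethylsilane
Conditions: LiN(iPr)2, THF, −78 °C; TBSCl, DMPU, −78 °C → rt
Reagents that add atoms: tert-butyldimethylsilyl chloride, CC(C)(C)[Si](C)(C)Cl
Why: γ-Deprotonation gives the extended ester enolate, which is O-silylated to the silyl dienol ether (its C1 geometry is not relevant to the open transition state of step 4).

Step 4
Reactants: 7 γ-nitro aldehyde; 9 silyl dienol ether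
Product: 10 methyl (2E,5S,6R,7S)-6-[(2R)-1-[(tert-butyldimethylsilyl)oxy]-3-nitropropan-2-yl]-5-hydroxy-3,7,11-trimethyldodeca-2,10-dienoate
Conditions: SiCl4 (1.1 equiv), (S,S)-bisphosphoramide from N,N′-dimethyl-1,1′-binaphthyl-2,2′-diamine (5 mol %), iPr2NEt (10 mol %), CH2Cl2, −72 °C; sat. aq. NaHCO3 work-up
Reagents that add atoms: none
Why: In this Lewis-base-activated vinylogous Mukaiyama aldol addition the γ-carbon of 9 should attack the Si face of the aldehyde bound to the chiral trichlorosilyl cation, setting C5 (S) under catalyst control, and the open transition state with the s-trans diene should give the 2E enoate.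

Step 5
Reactants: 10 δ-hydroxy enoate
Product: 11 methyl (2E,5S,6R,7S)-5-[(tert-butyldimethylsilyl)oxy]-6-[(2R)-1-[(tert-butyldimethylsilyl)oxy]-3-nitropropan-2-yl]-3,7,11-trimethyldodeca-2,10-dienoate
Conditions: TBSOTf, 2,6-lutidine, CH2Cl2, −78 °C
Reagents that add atoms: tert-butyldimethylsilyl trifluoromethanesulfonate, CC(C)(C)[Si](C)(C)OS(=O)(=O)C(F)(F)F
Why: Silylation of the hindered secondary alcohol with the silyl triflate and a weak hindered base should leave the nitro group and enoate untouched (any silyl nitronate reverts on aqueous work-up).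

Step 6
Reactants: 11 bis-silyl enoate
Product: 12 (2E,5S,6R,7S)-5-[(tert-butyldimethylsilyl)oxy]-6-[(2R)-1-[(tert-butyldimethylsilyl)oxy]-3-nitropropan-2-yl]-3,7,11-trimethyldodeca-2,10-dien-1-ol
Conditions: (iBu)2AlH (2.5 equiv), CH2Cl2, −78 °C; aq. KNaC4H4O6 (potassium sodium tartrate)
Reagents that add atoms: none
Why: 1,2-Reduction of the enoate at low temperature should give the (E)-allylic alcohol, the nitroalkane and silyl ethers being inert to the aluminium hydride under these conditions.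

Step 7
Reactants: 12 nitro allylic alcohol
Product: 13 (2S,3R,4S)-2-{[(tert-butyldimethylsilyl)oxy]methyl}-3-[(1S,3E)-1-[(tert-butyldimethylsilyl)oxy]-5-hydroxy-3-methylpent-3-en-1-yl]-4,8-dimethylnon-7-enoic acid
Conditions: NaNO2 (3 equiv), AcOH (10 equiv), DMSO, 35 °C
Reagents that add atoms: sodium nitrite, [Na+].[O-]N=O; water, O
Why: This Nef-type oxidation of a primary nitroalkane (nitrosation to the nitrolic acid, nitrile oxide, hydrolysis) should give the carboxylic acid under buffered acidic conditions that do not epimerize the new α-carbon.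

Step 8
Reactants: 13 hydroxy acid
Product: 14 (3S,4R,5S)-3-{[(tert-butyldimethylsilyl)oxy]methyl}-4-[(1S,3E)-1-[(tert-butyldimethylsilyl)oxy]-5-hydroxy-3-methylpent-3-en-1-yl]-5,9-dimethyldec-8-en-2-one
Conditions: MeLi (4 equiv), Et2O, 0 °C → rt; poured into cold aq. NH4Cl
Reagents that add atoms: methyllithium, [Li]C
Why: Addition of MeLi to the lithium carboxylate stops at the dilithio gem-diolate, which releases the methyl ketone only on work-up, so over-addition and epimerization of the α-carbon should be avoided.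

Step 9
Reactants: 14 hydroxy methyl ketone
Product: 15 (2E,5S,6R,7S)-5-[(tert-butyldimethylsilyl)oxy]-6-[(2S)-1-[(tert-butyldimethylsilyl)oxy]-3-oxobutan-2-yl]-3,7,11-trimethyldodeca-2,10-dien-1-yl acetate
Conditions: Ac2O, pyridine, DMAP (cat.), CH2Cl2, 0 °C
Reagents that add atoms: acetic anhydride, CC(=O)OC(C)=O
Why: Acylation of the only free hydroxyl, the primary allylic one, installs the leaving group for the ring closure.

Step 10
Reactants: 15 keto allylic acetate
Product: 17 (2S,3R,4S,6E)-4-[(tert-butyldimethylsilyl)oxy]-2-{[(tert-butyldimethylsilyl)oxy]methyl}-6-methyl-3-[(2S)-6-methylhept-5-en-2-yl]cyclonon-6-en-1-one, via lithium enolate 16 (not isolated)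
Conditions: LiN(SiMe3)2 (1.05 equiv), LiCl, THF, −78 °C; then added over 6 h to Pd2(dba)3 (5 mol %), rac-BINAP (12 mol %), THF, 0 °C (final 2 mM); quenched at 0 °C
Reagents that add atoms: none
Why: Zerovalent palladium ionizes the allylic acetate of 16 to an η3-allyl complex over the future C3–C4–C5, and the kinetic lithium enolate (future C1–C2) attacks its unsubstituted terminus C3 to form the C2–C3 bond. The closest known reaction type is the Tsuji–Trost allylic alkylation of a preformed ketone enolate, here run intramolecularly at high dilution. The one ring closed is the nine-membered carbocycle, in a mode that places both enolate carbons and all three allyl carbons inside the ring (attack at the distal allyl terminus); the competing attack at C5 would give a seven-membered ring with a quaternary carbon. No stereocentre is created, C7, C8 and C9 are untouched, and the 4E geometry should be kept because syn–anti exchange at C5 would need a tertiary σ-allyl palladium. The step needs C- over O-allylation, C3 over C5 attack and an enolate that stays on the methyl side of the ketone; these are secured by the soft π-allyl electrophile, by the less hindered primary terminus, and by deprotonation at −78 °C with a non-equilibrating amide base before slow addition to the catalyst.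

Step 11
Reactants: 17 cyclononenone
Product: 18 (1E,4E,7S,8R,9S)-7-[(tert-butyldimethylsilyl)oxy]-9-{[(tert-butyldimethylsilyl)oxy]methyl}-5-methyl-8-[(2S)-6-methylhept-5-en-2-yl]cyclonona-1,4-dien-1-yl trifluoromethanesulfonate
Conditions: KN(SiMe3)2, PhNTf2, THF, −78 °C
Reagents that add atoms: N-phenylbis(trifluoromethanesulfonimide), O=S(=O)(N(c1ccccc1)S(=O)(=O)C(F)(F)F)C(F)(F)F
Why: Kinetic deprotonation at the ring CH2 (not the α-methine) and O-triflation of the enolate should give the enol triflate, whose double bond can only be cis within a ring that already holds a trans olefin (C9 and C3 cis).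

Step 12
Reactants: 18 enol triflate
Product: 19 (1E,4E,7S,8R,9S)-7-[(tert-butyldimethylsilyl)oxy]-9-(hydroxymethyl)-5-methyl-8-[(2S)-6-methylhept-5-en-2-yl]cyclonona-1,4-dien-1-yl trifluoromethanesulfonate
Conditions: HF·pyridine, pyridine, THF, 0 °C
Reagents that add atoms: none
Why: Buffered fluoride should cleave the unhindered primary silyl ether much faster than the secondary one flanked by C8.

Step 13
Reactants: 19 primary alcohol
Product: 20 (1E,4E,7S,8R,9S)-9-(acetoxymethyl)-7-[(tert-butyldimethylsilyl)oxy]-5-methyl-8-[(2S)-6-methylhept-5-en-2-yl]cyclonona-1,4-dien-1-yl trifluoromethanesulfonate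
Conditions: Ac2O, pyridine, DMAP (cat.), CH2Cl2, 0 °C
Reagents that add atoms: acetic anhydride, CC(=O)OC(C)=O
Why: Acetylation before the aldehyde exists avoids a free γ-hydroxy enal, which could close to a lactol.

Step 14
Reactants: 20 acetoxy enol triflate
Product: 21 (1E,4E,7S,8R,9R)-9-(acetoxymethyl)-7-[(tert-butyldimethylsilyl)oxy]-5-methyl-8-[(2S)-6-methylhept-5-en-2-yl]cyclonona-1,4-diene-1-carbaldehyde
Conditions: Pd(PPh3)4 (5 mol %), CO (1 atm), LiCl, Bu3SnH (slow addition), THF, 50 °C
Reagents that add atoms: carbon monoxide, [C-]#[O+]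
Why: In this Stille-type reductive carbonylation, oxidative addition into the vinyl triflate, CO insertion and hydride transfer from tin should give the enal with retention of the C1=C2 geometry (CHO trans to C3).

Step 15
Reactants: 21 silyl-protected enal
Product: 22 hydroxyacetyldictyolal, (1E,4E,7S,8R,9R)-9-(acetoxymethyl)-7-hydroxy-5-methyl-8-[(2S)-6-methylhept-5-en-2-yl]cyclonona-1,4-diene-1-carbaldehyde
Conditions: HF·pyridine, THF, 0 °C → rt
Reagents that add atoms: none
Why: Acidic fluoride removes the secondary silyl ether without touching the acetate, the enal or the base-sensitive doubly allylic C3 methylene.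

Compound list
1 | (tert-butyldimethylsilyloxy)acetaldehyde | CC(C)(C)[Si](C)(C)OCC=O | starting material
2 | nitromethane | C[N+](=O)[O-] | starting material
3 | rac-1-[(tert-butyldimethylsilyl)oxy]-3-nitropropan-2-ol (nitro alcohol) | CC(C)(C)[Si](C)(C)OCC(O)C[N+](=O)[O-] | intermediate
4 | rac-1-[(tert-butyldimethylsilyl)oxy]-3-nitropropan-2-yl methanesulfonate (nitro mesylate) | CC(C)(C)[Si](C)(C)OCC(OS(C)(=O)=O)C[N+](=O)[O-] | intermediate
5 | (E)-tert-butyldimethyl[(3-nitroprop-2-en-1-yl)oxy]silane | CC(C)(C)[Si](C)(C)OC/C=C/[N+](=O)[O-] | intermediate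
6 | (S)-citronellal, (3S)-3,7-dimethyloct-6-enal | O=CC[C@@H](C)CCC=C(C)C | starting material
7 | (2R,3S)-2-[(2R)-1-[(tert-butyldimethylsilyl)oxy]-3-nitropropan-2-yl]-3,7-dimethyloct-6-enal | CC(C)(C)[Si](C)(C)OC[C@H]([C@H](C=O)[C@@H](C)CCC=C(C)C)C[N+](=O)[O-] | intermediate
8 | methyl 3-methylbut-2-enoate | COC(=O)C=C(C)C | starting material
9 | (Z)-tert-butyl[(1-methoxy-3-methylbuta-1,3-dien-1-yl)oxy]dimethylsilane | C=C(C)/C=C(/OC)O[Si](C)(C)C(C)(C)C | intermediate
10 | methyl (2E,5S,6R,7S)-6-[(2R)-1-[(tert-butyldimethylsilyl)oxy]-3-nitropropan-2-yl]-5-hydroxy-3,7,11-trimethyldodeca-2,10-dienoate | CC(C)(C)[Si](C)(C)OC[C@H]([C@H]([C@@H](O)C/C(C)=C/C(=O)OC)[C@@H](C)CCC=C(C)C)C[N+](=O)[O-] | intermediate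
11 | methyl (2E,5S,6R,7S)-5-[(tert-butyldimethylsilyl)oxy]-6-[(2R)-1-[(tert-butyldimethylsilyl)oxy]-3-nitropropan-2-yl]-3,7,11-trimethyldodeca-2,10-dienoate | CC(C)(C)[Si](C)(C)OC[C@H]([C@H]([C@@H](O[Si](C)(C)C(C)(C)C)C/C(C)=C/C(=O)OC)[C@@H](C)CCC=C(C)C)C[N+](=O)[O-] | intermediate
12 | (2E,5S,6R,7S)-5-[(tert-butyldimethylsilyl)oxy]-6-[(2R)-1-[(tert-butyldimethylsilyl)oxy]-3-nitropropan-2-yl]-3,7,11-trimethyldodeca-2,10-dien-1-ol | CC(C)(C)[Si](C)(C)OC[C@H]([C@H]([C@@H](O[Si](C)(C)C(C)(C)C)C/C(C)=C/CO)[C@@H](C)CCC=C(C)C)C[N+](=O)[O-] | intermediate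
13 | (2S,3R,4S)-2-{[(tert-butyldimethylsilyl)oxy]methyl}-3-[(1S,3E)-1-[(tert-butyldimethylsilyl)oxy]-5-hydroxy-3-methylpent-3-en-1-yl]-4,8-dimethylnon-7-enoic acid | CC(C)(C)[Si](C)(C)OC[C@H]([C@H]([C@@H](O[Si](C)(C)C(C)(C)C)C/C(C)=C/CO)[C@@H](C)CCC=C(C)C)C(=O)O | intermediate
14 | (3S,4R,5S)-3-{[(tert-butyldimethylsilyl)oxy]methyl}-4-[(1S,3E)-1-[(tert-butyldimethylsilyl)oxy]-5-hydroxy-3-methylpent-3-en-1-yl]-5,9-dimethyldec-8-en-2-one | CC(C)(C)[Si](C)(C)OC[C@H]([C@H]([C@@H](O[Si](C)(C)C(C)(C)C)C/C(C)=C/CO)[C@@H](C)CCC=C(C)C)C(C)=O | intermediate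
15 | (2E,5S,6R,7S)-5-[(tert-butyldimethylsilyl)oxy]-6-[(2S)-1-[(tert-butyldimethylsilyl)oxy]-3-oxobutan-2-yl]-3,7,11-trimethyldodeca-2,10-dien-1-yl acetate | CC(C)(C)[Si](C)(C)OC[C@H]([C@H]([C@@H](O[Si](C)(C)C(C)(C)C)C/C(C)=C/COC(C)=O)[C@@H](C)CCC=C(C)C)C(C)=O | intermediate
16 | kinetic lithium enolate of 15 (CH2=C(OLi)– at the former acetyl group) | [Li+].CC(C)(C)[Si](C)(C)OC[C@H]([C@H]([C@@H](O[Si](C)(C)C(C)(C)C)C/C(C)=C/COC(C)=O)[C@@H](C)CCC=C(C)C)C(=C)[O-] | intermediate
17 | (2S,3R,4S,6E)-4-[(tert-butyldimethylsilyl)oxy]-2-{[(tert-butyldimethylsilyl)oxy]methyl}-6-methyl-3-[(2S)-6-methylhept-5-en-2-yl]cyclonon-6-en-1-one | CC(C)(C)[Si](C)(C)OC[C@H]1C(=O)CC/C=C(\C)C[C@H](O[Si](C)(C)C(C)(C)C)[C@@H]1[C@@H](C)CCC=C(C)C | intermediate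
18 | (1E,4E,7S,8R,9S)-7-[(tert-butyldimethylsilyl)oxy]-9-{[(tert-butyldimethylsilyl)oxy]methyl}-5-methyl-8-[(2S)-6-methylhept-5-en-2-yl]cyclonona-1,4-dien-1-yl trifluoromethanesulfonate | CC(C)(C)[Si](C)(C)OC[C@H]1/C(OS(=O)(=O)C(F)(F)F)=C\C/C=C(\C)C[C@H](O[Si](C)(C)C(C)(C)C)[C@@H]1[C@@H](C)CCC=C(C)C | intermediate
19 | (1E,4E,7S,8R,9S)-7-[(tert-butyldimethylsilyl)oxy]-9-(hydroxymethyl)-5-methyl-8-[(2S)-6-methylhept-5-en-2-yl]cyclonona-1,4-dien-1-yl trifluoromethanesulfonate | OC[C@H]1/C(OS(=O)(=O)C(F)(F)F)=C\C/C=C(\C)C[C@H](O[Si](C)(C)C(C)(C)C)[C@@H]1[C@@H](C)CCC=C(C)C | intermediate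
20 | (1E,4E,7S,8R,9S)-9-(acetoxymethyl)-7-[(tert-butyldimethylsilyl)oxy]-5-methyl-8-[(2S)-6-methylhept-5-en-2-yl]cyclonona-1,4-dien-1-yl trifluoromethanesulfonate | CC(=O)OC[C@H]1/C(OS(=O)(=O)C(F)(F)F)=C\C/C=C(\C)C[C@H](O[Si](C)(C)C(C)(C)C)[C@@H]1[C@@H](C)CCC=C(C)C | intermediate
21 | (1E,4E,7S,8R,9R)-9-(acetoxymethyl)-7-[(tert-butyldimethylsilyl)oxy]-5-methyl-8-[(2S)-6-methylhept-5-en-2-yl]cyclonona-1,4-diene-1-carbaldehyde | CC(=O)OC[C@H]1/C(C=O)=C\C/C=C(\C)C[C@H](O[Si](C)(C)C(C)(C)C)[C@@H]1[C@@H](C)CCC=C(C)C | intermediate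
22 | hydroxyacetyldictyolal, (1E,4E,7S,8R,9R)-9-(acetoxymethyl)-7-hydroxy-5-methyl-8-[(2S)-6-methylhept-5-en-2-yl]cyclonona-1,4-diene-1-carbaldehyde | CC(=O)OC[C@H]1/C(C=O)=C\C/C=C(\C)C[C@H](O)[C@@H]1[C@@H](C)CCC=C(C)C | target

Total step count: 15. Longest linear sequence: 14 steps (steps 1, 2 and 4–15, counted from 1; step 3 is a one-step side branch).

Steps most likely to fail

Step 10 (key step). The nine-membered closure is slow, so the kinetic enolate may equilibrate by proton transfer and alkylate through the methine carbon (seven-membered ring), the allyl complex may lose a β-hydride to a diene, or chains may oligomerize. The fallback sets out from 15 and comes back at 17. The kinetic enolate of 15 (LiN(SiMe3)2, THF, −78 °C) is C-sulfonylated with PhSO2F to the acyclic β-keto sulfone F1. Its doubly stabilized carbanion is cyclized under soft Tsuji–Trost conditions (Pd(PPh3)4, Ph2PCH2CH2PPh2, N,O-bis(trimethylsilyl)acetamide, KOAc (cat.), THF, reflux, slow addition) to the cyclic β-keto sulfone F2. SmI2 (THF/MeOH, −78 °C) then removes the sulfonyl group and should give 17.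

Step 4. The hindered α-branched aldehyde may react sluggishly with the chiral silicon Lewis acid, or its inherent facial bias may override the catalyst and erode the selectivity at C5. The fallback sets out from 7 and comes back at 10. The dienolate 9 is added under substrate control with BF3·OEt2 (CH2Cl2, −78 °C). The Felkin-type C5 epimer F3 expected from this mode is inverted by a Mitsunobu reaction (4-nitrobenzoic acid, PPh3, diisopropyl azodicarboxylate, toluene, 0 °C → rt) to the (5S)-4-nitrobenzoate F4, and methanolysis (K2CO3, MeOH, 0 °C) should give 10.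

Step 14. Hydride transfer to the vinylpalladium species may outrun CO insertion at the hindered ring carbon and give the reduced diene in place of the aldehyde. The fallback sets out from 20 and comes back at 21. Stille coupling of 20 with Bu3SnCH2OH (Pd(PPh3)4, LiCl, dioxane, 90 °C) gives the allylic alcohol F5, which is oxidized with MnO2 (CH2Cl2, rt) to 21.

Further compounds
F1 | step 10 | acyclic β-keto sulfone, 15 carrying a phenylsulfonyl group on the ketone methyl: (2E,5S,6R,7S)-5-[(tert-butyldimethylsilyl)oxy]-6-[(2S)-1-[(tert-butyldimethylsilyl)oxy]-3-oxo-4-(phenylsulfonyl)butan-2-yl]-3,7,11-trimethyldodeca-2,10-dien-1-yl acetate | CC(C)(C)[Si](C)(C)OC[C@H]([C@H]([C@@H](O[Si](C)(C)C(C)(C)C)C/C(C)=C/COC(C)=O)[C@@H](C)CCC=C(C)C)C(=O)CS(=O)(=O)c1ccccc1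
F2 | step 10 | cyclic β-keto sulfone, 17 carrying a phenylsulfonyl group at C9 (both C9 epimers) | CC(C)(C)[Si](C)(C)OC[C@H]1C(=O)C(S(=O)(=O)c2ccccc2)C/C=C(\C)C[C@H](O[Si](C)(C)C(C)(C)C)[C@@H]1[C@@H](C)CCC=C(C)C
F3 | step 4 | (5R)-epimer of 10, methyl (2E,5R,6R,7S)-6-[(2R)-1-[(tert-butyldimethylsilyl)oxy]-3-nitropropan-2-yl]-5-hydroxy-3,7,11-trimethyldodeca-2,10-dienoate | CC(C)(C)[Si](C)(C)OC[C@H]([C@H]([C@H](O)C/C(C)=C/C(=O)OC)[C@@H](C)CCC=C(C)C)C[N+](=O)[O-]
F4 | step 4 | (5S)-4-nitrobenzoate of 10, methyl (2E,5S,6R,7S)-6-[(2R)-1-[(tert-butyldimethylsilyl)oxy]-3-nitropropan-2-yl]-3,7,11-trimethyl-5-[(4-nitrobenzoyl)oxy]dodeca-2,10-dienoate | CC(C)(C)[Si](C)(C)OC[C@H]([C@H]([C@@H](OC(=O)c1ccc(cc1)[N+](=O)[O-])C/C(C)=C/C(=O)OC)[C@@H](C)CCC=C(C)C)C[N+](=O)[O-]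
F5 | step 14 | allylic alcohol, 21 with CH2OH in place of CHO at C1: [(1R,2R,3S,5E,8E)-3-[(tert-butyldimethylsilyl)oxy]-9-(hydroxymethyl)-5-methyl-2-[(2S)-6-methylhept-5-en-2-yl]cyclonona-5,8-dien-1-yl]methyl acetate | CC(=O)OC[C@H]1/C(CO)=C\C/C=C(\C)C[C@H](O[Si](C)(C)C(C)(C)C)[C@@H]1[C@@H](C)CCC=C(C)C
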